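**Retrosynthetic overview**
1. Target ⇐ desilylation, ene-type chlorination of the C5=C6 alkene (gives 6-Cl and the C5=C16 methylene) and C13=C14 dehydrogenation of a tetracyclic 2,8-ether lactone.
2. Oxane ring (O–C8) ⇐ transannular oxa-Michael addition of the C2 alkoxide to a C8=C17 butenolide; C11-OAc ⇐ the silyl enol ether left by the carbocyclization.
3. Cyclohexane ring (C1–C10) ⇐ transannular radical closure of a 14-membered 1,2-epoxy-10-en-12-one, the radical counterpart of the cembrane-to-briarane closure.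
4. 14-membered ring ⇐ ring-closing metathesis (C10=C11); butenolide ⇐ Nozaki–Hiyama–Kishi coupling/lactonization of an enol triflate with a lactol; C9 ⇐ asymmetric vinylation.
5. Chain ⇐ geranial + senecioate dienolate (asymmetric vinylogous aldol lactone). Ring order: butenolide → 14-membered carbocycle → cyclohexane → oxane.

Assumption: intermediates carry briarane numbering (ring carbons C1–C14, C15 on C1, C16 on C5, lactone carbons C17–C19 with C18 on C17, C20 on C11), and geranial (E-citral) is taken as a commercial commodity.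

**Route**

Step 1
Reactants: 1 methyl 3-methylbut-2-enoate
Product: 2 1-methoxy-3-methyl-1-(trimethylsilyloxy)buta-1,3-diene
Conditions: LiN(i-Pr)2, THF, −78 °C; Me3SiCl
Reagents that add atoms: chlorotrimethylsilane, C[Si](C)(C)Cl
Why: Kinetic γ-deprotonation of the senecioate gives the extended enolate, which is O-silylated to the silyl dienolate needed for a vinylogous Mukaiyama aldol reaction (no stereocenter).

Step 2
Reactants: 3 geranial; 2 1-methoxy-3-methyl-1-(trimethylsilyloxy)buta-1,3-diene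
Product: 4 (6R)-6-[(1E)-2,6-dimethylhepta-1,5-dien-1-yl]-4-methyl-5,6-dihydro-2H-pyran-2-one
Conditions: Cu(OTf)2 (10 mol %), (R)-Tol-BINAP, Bu4N[Ph3SiF2], THF, −78 °C to rt
Reagents that add atoms: none
Why: Copper fluoride–Tol-BINAP-catalyzed vinylogous Mukaiyama aldol reaction in which the chiral copper dienolate adds through its γ-carbon to one face of the enal carbonyl to set C3 (R), and the Z-configured aldolate lactonizes with loss of MeOSiMe3, which also locks C5=C6 as Z.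

Step 3
Reactants: 4 (6R)-6-[(1E)-2,6-dimethylhepta-1,5-dien-1-yl]-4-methyl-5,6-dihydro-2H-pyran-2-one
Product: 5 (6R)-6-[(1E)-2,6-dimethylhepta-1,5-dien-1-yl]-4-methyl-5,6-dihydro-2H-pyran-2-ol
Conditions: i-Bu2AlH, CH2Cl2, −78 °C
Reagents that add atoms: none
Why: Half-reduction of the unsaturated δ-lactone stops at the tetrahedral aluminate and gives the lactol, a masked (Z)-enal at C7 with latent C3-OH (anomeric center inconsequential).

Step 4
Reactants: 6 methyl 4,4-dimethoxy-3-oxobutanoate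
Product: 7 methyl 4,4-dimethoxy-2-methyl-3-oxobutanoate
Conditions: K2CO3, MeI, acetone, rt
Reagents that add atoms: iodomethane, CI
Why: C-alkylation of the β-keto ester enolate installs C18; the stereocenter formed is erased in step 5.

Step 5
Reactants: 7 methyl 4,4-dimethoxy-2-methyl-3-oxobutanoate
Product: 8 methyl (2Z)-4,4-dimethoxy-2-methyl-3-(trifluoromethanesulfonyloxy)but-2-enoate
Conditions: Tf2O, aq. LiOH, toluene, 5 °C
Reagents that add atoms: trifluoromethanesulfonic anhydride, O=S(=O)(OS(=O)(=O)C(F)(F)F)C(F)(F)F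
Why: Stereoselective enol triflation in which the chelated lithium Z-enolate is O-sulfonylated, placing triflate and ester cis as the later lactonization requires.

Step 6
Reactants: 5 (6R)-6-[(1E)-2,6-dimethylhepta-1,5-dien-1-yl]-4-methyl-5,6-dihydro-2H-pyran-2-ol; 8 methyl (2Z)-4,4-dimethoxy-2-methyl-3-(trifluoromethanesulfonyloxy)but-2-enoate
Product: 10 (5S)-5-[(1Z,4R,5E)-4-(tert-butyldimethylsilyloxy)-2,6,10-trimethylundeca-1,5,9-trien-1-yl]-4-(dimethoxymethyl)-3-methylfuran-2(5H)-one, via butenolide alcohol 9 (not isolated)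
Conditions: CrCl2, NiCl2 (2 mol %), chiral oxazoline–sulfonamide ligand (Kishi type), Et3N, THF, rt; crude; then t-BuMe2SiOTf, 2,6-lutidine, CH2Cl2, −78 °C
Reagents that add atoms: tert-butyldimethylsilyl trifluoromethanesulfonate, CC(C)(C)[Si](C)(C)OS(=O)(=O)C(F)(F)F
Why: Nozaki–Hiyama–Kishi coupling, lactonization and silylation: the vinylchromium species from the enol triflate adds to the open enal tautomer of 5 with the ligand-bound chromium choosing the carbonyl face (sets C7, S at this stage), the chromium alkoxide closes onto the cis ester to the butenolide, and the liberated C3-OH is silylated.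

Step 7
Reactants: 10 (5S)-5-[(1Z,4R,5E)-4-(tert-butyldimethylsilyloxy)-2,6,10-trimethylundeca-1,5,9-trien-1-yl]-4-(dimethoxymethyl)-3-methylfuran-2(5H)-one
Product: 11 (2S)-2-[(1Z,4R,5E)-4-(tert-butyldimethylsilyloxy)-2,6,10-trimethylundeca-1,5,9-trien-1-yl]-4-methyl-5-oxo-2,5-dihydrofuran-3-carbaldehyde
Conditions: LiBF4, MeCN/H2O (50:1), 50 °C
Reagents that add atoms: water, O
Why: Mild Lewis-acid acetal hydrolysis unveils the C9 aldehyde before any epoxide is present, leaving the secondary silyl ether and the butenolide intact.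

Step 8
Reactants: 11 (2S)-2-[(1Z,4R,5E)-4-(tert-butyldimethylsilyloxy)-2,6,10-trimethylundeca-1,5,9-trien-1-yl]-4-methyl-5-oxo-2,5-dihydrofuran-3-carbaldehyde
Product: 13 (1S)-1-{(2S)-2-[(1Z,4R,5E)-4-(tert-butyldimethylsilyloxy)-2,6,10-trimethylundeca-1,5,9-trien-1-yl]-4-methyl-5-oxo-2,5-dihydrofuran-3-yl}prop-2-en-1-yl acetate, via C9 allylic alcohol 12 (not isolated)
Conditions: vinyl bromide, CrCl2, NiCl2 (2 mol %), chiral oxazoline–sulfonamide ligand (Kishi type), Et3N, THF, 0 °C; then Ac2O, pyridine, DMAP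
Reagents that add atoms: vinyl bromide, C=CBr; acetic anhydride, CC(=O)OC(C)=O
Why: Catalyst-controlled Nozaki–Hiyama–Kishi vinylation in which the ligand-bound vinylchromium adds to one face of the formyl group to set C9 (S), and the chromium alkoxide is acetylated in the same flask.

Step 9
Reactants: 13 (1S)-1-{(2S)-2-[(1Z,4R,5E)-4-(tert-butyldimethylsilyloxy)-2,6,10-trimethylundeca-1,5,9-trien-1-yl]-4-methyl-5-oxo-2,5-dihydrofuran-3-yl}prop-2-en-1-yl acetate
Product: 15 (1S)-1-{(2S)-2-[(1Z,4R,5E)-4-(tert-butyldimethylsilyloxy)-2,6,10-trimethyl-9-oxoundeca-1,5,10-trien-1-yl]-4-methyl-5-oxo-2,5-dihydrofuran-3-yl}prop-2-en-1-yl acetate, via allylic hydroperoxide 14 (not isolated)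
Conditions: O2, tetraphenylporphyrin (cat.), hν, CH2Cl2, 0 °C; then Ac2O, pyridine, DMAP
Reagents that add atoms: dioxygen, O=O
Why: Schenck ene reaction of singlet oxygen at the most electron-rich (isopropylidene) alkene gives the secondary allylic hydroperoxide, which Ac2O/pyridine dehydrates (Kornblum–DeLaMare-type elimination) to the isopropenyl ketone carrying the C12 carbonyl; the tertiary hydroperoxide regioisomer is the main by-product, and the other two trisubstituted alkenes are slowed by their allylic oxygen substituents.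

Step 10
Reactants: 15 (1S)-1-{(2S)-2-[(1Z,4R,5E)-4-(tert-butyldimethylsilyloxy)-2,6,10-trimethyl-9-oxoundeca-1,5,10-trien-1-yl]-4-methyl-5-oxo-2,5-dihydrofuran-3-yl}prop-2-en-1-yl acetate
Product: 16 the (1S,2S)-1,2-epoxide of 15 (briarane C1–C2; C3 R, C7 S, C9 S)
Conditions: ent-Shi ketone (L-fructose-derived, 30 mol %), KHSO5 (as 2KHSO5·KHSO4·K2SO4), K2CO3, MeCN/dimethoxymethane/aq. buffer, 0 °C
Reagents that add atoms: potassium peroxymonosulfate, [K+].[O-]S(=O)(=O)OO
Why: Shi asymmetric epoxidation in which the chiral dioxirane attacks the only remaining electron-rich E-trisubstituted alkene through a spiro transition state, the catalyst antipode fixing C2, while the Z alkene, the vinyl group and the enone react far more slowly.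

Step 11
Reactants: 16 the (1S,2S)-1,2-epoxide of 15
Product: 17 (1S,2S,3R,5Z,7S,9S,10E)-9-acetoxy-3-(tert-butyldimethylsilyloxy)-1,2-epoxy-12-oxo-1,10-seco-briara-5,8(17),10-trien-19,7-olide (14-membered carbocycle)
Conditions: second-generation Grubbs catalyst, RuCl2(=CHPh)(H2IMes)(PCy3) (10 mol %), toluene, 80 °C, 1 mM
Reagents that add atoms: none
Why: Ring-closing metathesis between the allylic acetate vinyl group and the isopropenyl ketone expels ethylene and closes the 14-membered ring as the thermodynamically favored (E)-trisubstituted enone; no stereocenter is formed.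

Step 12
Reactants: 17 (1S,2S,3R,5Z,7S,9S,10E)-9-acetoxy-3-(tert-butyldimethylsilyloxy)-1,2-epoxy-12-oxo-1,10-seco-briara-5,8(17),10-trien-19,7-olide
Product: 18 (1S,2R,3R,5Z,7S,9S,10R)-9-acetoxy-3-(tert-butyldimethylsilyloxy)-2,12-bis(trimethylsilyloxy)briara-5,8(17),11-trien-19,7-olide
Conditions: Cp2TiCl2 (20 mol %), Mn dust, Me3SiCl, 2,4,6-collidine, THF, rt, 5 mM
Reagents that add atoms: chlorotrimethylsilane, C[Si](C)(C)Cl
Why: Proposed new method: Cp2TiCl (trivalent titanium, formed in the flask) opens the trisubstituted epoxide homolytically to the tertiary C1 radical with O2 on titanium, this nucleophilic radical adds across the ring in a 6-endo Giese mode to C10 of the facing enone through a chair with the C2 and C9 arms both equatorial (trans fusion, setting C1 and C10, with the face dictated by the C2 and C9 stereocenters and A(1,3) strain at C9), a second Cp2TiCl reduces the α-keto radical to the titanium enolate, and Me3SiCl traps both Ti–O bonds as the C2 silyl ether and the regiodefined C11=C12 silyl enol ether while turning titanium over; the closest known reactions are titanocene-mediated radical cyclizations of epoxypolyprenes and of epoxides onto α,β-unsaturated carbonyl compounds.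

Step 13
Reactants: 18 (1S,2R,3R,5Z,7S,9S,10R)-9-acetoxy-3-(tert-butyldimethylsilyloxy)-2,12-bis(trimethylsilyloxy)briara-5,8(17),11-trien-19,7-olide
Product: 21 (1S,2R,3R,5Z,7S,8R,9S,10S,11S,17R)-9,11-diacetoxy-3-(tert-butyldimethylsilyloxy)-2,8-epoxy-12-oxobriar-5-en-19,7-olide, via acetoxy ketone silyl ether 19 (not isolated), via acetoxy hydroxy ketone 20 (not isolated)
Conditions: Pb(OAc)4, CH2Cl2, −20 °C; aq. citric acid, THF; then DBU, CH2Cl2, 0 °C
Reagents that add atoms: lead tetraacetate, CC(=O)O[Pb](OC(C)=O)(OC(C)=O)OC(C)=O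
Why: Rubottom-type oxidation of the silyl enol ether delivers acetate to C11 from the face opposite the C9 arm and the axial C15 methyl (C11 S), mild acid frees the C2 hydroxyl, and DBU promotes a transannular 6-exo oxa-Michael addition of O2 to C8 of the butenolide, where the cis-2,6-diaxial bridge demanded by the ten-membered ring fixes C8 and protonation of the lactone enolate on the face away from C9 gives C17 (R).

Step 14
Reactants: 21 (1S,2R,3R,5Z,7S,8R,9S,10S,11S,17R)-9,11-diacetoxy-3-(tert-butyldimethylsilyloxy)-2,8-epoxy-12-oxobriar-5-en-19,7-olide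
Product: 22 (1S,2R,3R,5Z,7S,8R,9S,10S,11S,17R)-9,11-diacetoxy-3-(tert-butyldimethylsilyloxy)-2,8-epoxy-12-oxobriara-5,13-dien-19,7-olide
Conditions: IBX, 4-methoxypyridine N-oxide, DMSO, rt
Reagents that add atoms: none
Why: IBX dehydrogenation of the ketone can only proceed toward C13 because C11 is quaternary, giving the C13=C14 enone without touching a stereocenter.

Step 15
Reactants: 22 (1S,2R,3R,5Z,7S,8R,9S,10S,11S,17R)-9,11-diacetoxy-3-(tert-butyldimethylsilyloxy)-2,8-epoxy-12-oxobriara-5,13-dien-19,7-olide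
Product: 23 (1S,2R,3R,6S,7R,8S,9S,10S,11S,17R)-9,11-diacetoxy-3-(tert-butyldimethylsilyloxy)-6-chloro-2,8-epoxy-12-oxobriara-5(16),13-dien-19,7-olide
Conditions: N-chlorosuccinimide, PhSeCl (10 mol %), CH2Cl2, rt
Reagents that add atoms: N-chlorosuccinimide, O=C1CCC(=O)N1Cl
Why: Selenium-catalyzed ene-type allylic chlorination in which the electrophile adds to the only electron-rich alkene, chlorine ends on C6 with the double bond shifting to the exocyclic C5=C16 position, and attack on the exposed convex face of the bridged oxocane away from the ether bridge is expected to set C6 (S).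

Step 16
Reactants: 23 (1S,2R,3R,6S,7R,8S,9S,10S,11S,17R)-9,11-diacetoxy-3-(tert-butyldimethylsilyloxy)-6-chloro-2,8-epoxy-12-oxobriara-5(16),13-dien-19,7-olide
Product: 24 CNP0253524.4, (1S,2R,3R,6S,7R,8S,9S,10S,11S,17R)-9,11-diacetoxy-6-chloro-2,8-epoxy-3-hydroxy-12-oxobriara-5(16),13-dien-19,7-olide
Conditions: HF·pyridine, THF, 0 °C to rt
Reagents that add atoms: none
Why: Fluoride-mediated desilylation cleaves the secondary silyl ether without affecting the acetates, lactone, enone or allylic chloride and gives the target.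

**Compound list**
1 | methyl 3-methylbut-2-enoate | COC(=O)C=C(C)C | starting material
2 | 1-methoxy-3-methyl-1-(trimethylsilyloxy)buta-1,3-diene (ketene acetal geometry not controlled) | C=C(C)C=C(OC)O[Si](C)(C)C | intermediate
3 | geranial, (2E)-3,7-dimethylocta-2,6-dienal | CC(C)=CCC/C(C)=C/C=O | starting material
4 | (6R)-6-[(1E)-2,6-dimethylhepta-1,5-dien-1-yl]-4-methyl-5,6-dihydro-2H-pyran-2-one | CC1=CC(=O)O[C@H](C1)/C=C(\C)CCC=C(C)C | intermediate
5 | (6R)-6-[(1E)-2,6-dimethylhepta-1,5-dien-1-yl]-4-methyl-5,6-dihydro-2H-pyran-2-ol (anomer mixture) | CC1=CC(O)O[C@H](C1)/C=C(\C)CCC=C(C)C | intermediate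
6 | methyl 4,4-dimethoxy-3-oxobutanoate | COC(OC)C(=O)CC(=O)OC | starting material
7 | methyl 4,4-dimethoxy-2-methyl-3-oxobutanoate (racemic) | COC(OC)C(=O)C(C)C(=O)OC | intermediate
8 | methyl (2Z)-4,4-dimethoxy-2-methyl-3-(trifluoromethanesulfonyloxy)but-2-enoate | COC(=O)/C(C)=C(\OS(=O)(=O)C(F)(F)F)C(OC)OC | intermediate
9 | (5S)-4-(dimethoxymethyl)-5-[(1Z,4R,5E)-4-hydroxy-2,6,10-trimethylundeca-1,5,9-trien-1-yl]-3-methylfuran-2(5H)-one | COC(OC)C1=C(C)C(=O)O[C@H]1/C=C(C)\C[C@@H](O)/C=C(\C)CCC=C(C)C | intermediate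
10 | (5S)-5-[(1Z,4R,5E)-4-(tert-butyldimethylsilyloxy)-2,6,10-trimethylundeca-1,5,9-trien-1-yl]-4-(dimethoxymethyl)-3-methylfuran-2(5H)-one | COC(OC)C1=C(C)C(=O)O[C@H]1/C=C(C)\C[C@@H](O[Si](C)(C)C(C)(C)C)/C=C(\C)CCC=C(C)C | intermediate
11 | (2S)-2-[(1Z,4R,5E)-4-(tert-butyldimethylsilyloxy)-2,6,10-trimethylundeca-1,5,9-trien-1-yl]-4-methyl-5-oxo-2,5-dihydrofuran-3-carbaldehyde | O=CC1=C(C)C(=O)O[C@H]1/C=C(C)\C[C@@H](O[Si](C)(C)C(C)(C)C)/C=C(\C)CCC=C(C)C | intermediate
12 | (5S)-5-[(1Z,4R,5E)-4-(tert-butyldimethylsilyloxy)-2,6,10-trimethylundeca-1,5,9-trien-1-yl]-4-[(1S)-1-hydroxyprop-2-en-1-yl]-3-methylfuran-2(5H)-one | C=C[C@H](O)C1=C(C)C(=O)O[C@H]1/C=C(C)\C[C@@H](O[Si](C)(C)C(C)(C)C)/C=C(\C)CCC=C(C)C | intermediate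
13 | (1S)-1-{(2S)-2-[(1Z,4R,5E)-4-(tert-butyldimethylsilyloxy)-2,6,10-trimethylundeca-1,5,9-trien-1-yl]-4-methyl-5-oxo-2,5-dihydrofuran-3-yl}prop-2-en-1-yl acetate | C=C[C@H](OC(C)=O)C1=C(C)C(=O)O[C@H]1/C=C(C)\C[C@@H](O[Si](C)(C)C(C)(C)C)/C=C(\C)CCC=C(C)C | intermediate
14 | 13 with the chain terminus as the C12 hydroperoxide and isopropenyl group: side chain (1Z,4R,5E)-4-(tert-butyldimethylsilyloxy)-9-hydroperoxy-2,6,10-trimethylundeca-1,5,10-trien-1-yl (C12 epimers) | C=C[C@H](OC(C)=O)C1=C(C)C(=O)O[C@H]1/C=C(C)\C[C@@H](O[Si](C)(C)C(C)(C)C)/C=C(\C)CCC(OO)C(C)=C | intermediate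
15 | (1S)-1-{(2S)-2-[(1Z,4R,5E)-4-(tert-butyldimethylsilyloxy)-2,6,10-trimethyl-9-oxoundeca-1,5,10-trien-1-yl]-4-methyl-5-oxo-2,5-dihydrofuran-3-yl}prop-2-en-1-yl acetate | C=C[C@H](OC(C)=O)C1=C(C)C(=O)O[C@H]1/C=C(C)\C[C@@H](O[Si](C)(C)C(C)(C)C)/C=C(\C)CCC(=O)C(C)=C | intermediate
16 | (1S,2S)-1,2-epoxide of 15 (briarane numbering; oxirane carbon C2 bears H, C1 bears C15 and the C14–C11 keto-isopropenyl arm; C3 R, C7 S, C9 S) | C=C[C@H](OC(C)=O)C1=C(C)C(=O)O[C@H]1/C=C(C)\C[C@@H](O[Si](C)(C)C(C)(C)C)[C@@H]2O[C@@]2(C)CCC(=O)C(C)=C | intermediate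
17 | (1S,2S,3R,5Z,7S,9S,10E)-9-acetoxy-3-(tert-butyldimethylsilyloxy)-1,2-epoxy-12-oxo-1,10-seco-briara-5,8(17),10-trien-19,7-olide (14-membered carbocycle) | CC(=O)O[C@H]1/C=C(\C)C(=O)CC[C@]2(C)O[C@H]2[C@H](O[Si](C)(C)C(C)(C)C)C/C(C)=C\[C@@H]3OC(=O)C(C)=C13 | intermediate
18 | (1S,2R,3R,5Z,7S,9S,10R)-9-acetoxy-3-(tert-butyldimethylsilyloxy)-2,12-bis(trimethylsilyloxy)briara-5,8(17),11-trien-19,7-olide | CC(=O)O[C@H]1[C@H]4C(C)=C(O[Si](C)(C)C)CC[C@]4(C)[C@@H](O[Si](C)(C)C)[C@H](O[Si](C)(C)C(C)(C)C)C/C(C)=C\[C@@H]3OC(=O)C(C)=C13 | intermediate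
19 | (1S,2R,3R,5Z,7S,9S,10S,11S)-9,11-diacetoxy-3-(tert-butyldimethylsilyloxy)-12-oxo-2-(trimethylsilyloxy)briara-5,8(17)-dien-19,7-olide | CC(=O)O[C@H]1[C@H]4[C@](C)(OC(C)=O)C(=O)CC[C@]4(C)[C@@H](O[Si](C)(C)C)[C@H](O[Si](C)(C)C(C)(C)C)C/C(C)=C\[C@@H]3OC(=O)C(C)=C13 | intermediate
20 | (1S,2R,3R,5Z,7S,9S,10S,11S)-9,11-diacetoxy-3-(tert-butyldimethylsilyloxy)-2-hydroxy-12-oxobriara-5,8(17)-dien-19,7-olide | CC(=O)O[C@H]1[C@H]4[C@](C)(OC(C)=O)C(=O)CC[C@]4(C)[C@@H](O)[C@H](O[Si](C)(C)C(C)(C)C)C/C(C)=C\[C@@H]3OC(=O)C(C)=C13 | intermediate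
21 | (1S,2R,3R,5Z,7S,8R,9S,10S,11S,17R)-9,11-diacetoxy-3-(tert-butyldimethylsilyloxy)-2,8-epoxy-12-oxobriar-5-en-19,7-olide | C/C=1C[C@@H](O[Si](C)(C)C(C)(C)C)[C@@H]2O[C@@]3([C@@H](C)C(=O)O[C@H]3\C=1)[C@@H](OC(C)=O)[C@@H]1[C@]2(C)CCC(=O)[C@@]1(C)OC(C)=O | intermediate
22 | (1S,2R,3R,5Z,7S,8R,9S,10S,11S,17R)-9,11-diacetoxy-3-(tert-butyldimethylsilyloxy)-2,8-epoxy-12-oxobriara-5,13-dien-19,7-olide | C/C=1C[C@@H](O[Si](C)(C)C(C)(C)C)[C@@H]2O[C@@]3([C@@H](C)C(=O)O[C@H]3\C=1)[C@@H](OC(C)=O)[C@@H]1[C@]2(C)C=CC(=O)[C@@]1(C)OC(C)=O | intermediate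
23 | (1S,2R,3R,6S,7R,8S,9S,10S,11S,17R)-9,11-diacetoxy-3-(tert-butyldimethylsilyloxy)-6-chloro-2,8-epoxy-12-oxobriara-5(16),13-dien-19,7-olide | C=C1C[C@@H](O[Si](C)(C)C(C)(C)C)[C@@H]2O[C@@]3([C@@H](C)C(=O)O[C@H]3[C@H]1Cl)[C@@H](OC(C)=O)[C@@H]1[C@]2(C)C=CC(=O)[C@@]1(C)OC(C)=O | intermediate
24 | CNP0253524.4, (1S,2R,3R,6S,7R,8S,9S,10S,11S,17R)-9,11-diacetoxy-6-chloro-2,8-epoxy-3-hydroxy-12-oxobriara-5(16),13-dien-19,7-olide | C=C1C[C@@H](O)[C@@H]2O[C@@]3([C@@H](C)C(=O)O[C@H]3[C@H]1Cl)[C@@H](OC(C)=O)[C@@H]1[C@]2(C)C=CC(=O)[C@@]1(C)OC(C)=O | target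

**Totals and risks**
Total step count: 16. Longest linear sequence: 14 steps (steps 1–3, then 6–16).

Most likely to fail, with one fallback each:

Step 12. The transannular radical addition competes with β-hydride loss from the titanium-bound radical and with 5-exo attack of the C1 radical on the C5=C6 alkene. Fallback, from 17 back to 18: with excess Cp2TiCl and no Me3SiCl the epoxide is isomerized to the exocyclic allylic alcohol F1 (C2-OH, C1=C15 methylene). Hydrogen-atom transfer from an iron hydride (Fe(acac)3, PhSiH3, EtOH/ethylene glycol, 60 °C) to the terminal methylene then regenerates the same tertiary C1 radical free of titanium, which closes onto C10 to give the hydroxy ketone F2. Thermodynamic silylation (Me3SiCl, NaI, Et3N, MeCN) toward C11 and at O2 gives 18.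

Step 11. Metathesis must build a trisubstituted enone inside a 14-membered ring, and the isopropenyl ketone is a sluggish partner. Fallback, from 16 back to 17: Luche reduction (NaBH4, CeCl3·7H2O, MeOH, −40 °C) converts the ketone into the isopropenyl carbinol F3 (C12 epimers), whose free allylic hydroxyl activates the 1,1-disubstituted alkene. Ring-closing metathesis then gives the macrocyclic allylic alcohol F4, and Dess–Martin oxidation returns to 17 (any Z isomer equilibrated with catalytic iodine).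

Step 8. Catalyst control at C9 on the hindered, electron-poor formyl butenolide may give poor selectivity. Fallback, from 11 back to 12: vinylmagnesium bromide with CeCl3 (THF, −78 °C) adds to 11 to give the C9-epimeric allylic alcohols F5. Dess–Martin oxidation gives the vinyl ketone F6, and Corey–Bakshi–Shibata reduction (oxazaborolidine, catecholborane, −78 °C; large butenolide against small vinyl) delivers 12, which is acetylated as in step 8 to 13.

Further compounds
F1 | step 12 | (2R,3R,5Z,7S,9S,10E)-9-acetoxy-3-(tert-butyldimethylsilyloxy)-2-hydroxy-12-oxo-1,10-seco-briara-1(15),5,8(17),10-tetraen-19,7-olide | CC(=O)O[C@H]1/C=C(\C)C(=O)CCC(=C)[C@@H](O)[C@H](O[Si](C)(C)C(C)(C)C)C/C(C)=C\[C@@H]3OC(=O)C(C)=C13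
F2 | step 12 | (1S,2R,3R,5Z,7S,9S,10S)-9-acetoxy-3-(tert-butyldimethylsilyloxy)-2-hydroxy-12-oxobriara-5,8(17)-dien-19,7-olide (C11 epimers) | CC(=O)O[C@H]1[C@H]4C(C)C(=O)CC[C@]4(C)[C@@H](O)[C@H](O[Si](C)(C)C(C)(C)C)C/C(C)=C\[C@@H]3OC(=O)C(C)=C13
F3 | step 11 | 16 with the C12 ketone reduced to the alcohol (isopropenyl carbinol, C12 epimers) | C=C[C@H](OC(C)=O)C1=C(C)C(=O)O[C@H]1/C=C(C)\C[C@@H](O[Si](C)(C)C(C)(C)C)[C@@H]2O[C@@]2(C)CCC(O)C(C)=C
F4 | step 11 | 17 with the C12 ketone as the alcohol (macrocyclic allylic alcohol, C12 epimers) | CC(=O)O[C@H]1/C=C(\C)C(O)CC[C@]2(C)O[C@H]2[C@H](O[Si](C)(C)C(C)(C)C)C/C(C)=C\[C@@H]3OC(=O)C(C)=C13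
F5 | step 8 | 12 as the mixture of C9 epimers | C=CC(O)C1=C(C)C(=O)O[C@H]1/C=C(C)\C[C@@H](O[Si](C)(C)C(C)(C)C)/C=C(\C)CCC=C(C)C
F6 | step 8 | (5S)-5-[(1Z,4R,5E)-4-(tert-butyldimethylsilyloxy)-2,6,10-trimethylundeca-1,5,9-trien-1-yl]-3-methyl-4-(prop-2-enoyl)furan-2(5H)-one | C=CC(=O)C1=C(C)C(=O)O[C@H]1/C=C(C)\C[C@@H](O[Si](C)(C)C(C)(C)C)/C=C(\C)CCC=C(C)C
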